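Monday's small charge of starting material reached a given percent of target sooner than Tuesday's larger one; the question is by how much.

the same everywhere: gas 2.2 mM (held)
- Monday's: starting material 0.0050 M; run made earlier
- Tuesday's: starting material 0.020 M; run made earlier
- flask: starting material 0.010 M; time 15 h

| run | time / h | target / % |
|---|---|---|
| Monday's | 1.33 | 5.5 |
| Monday's | 2.50 | 13.6 |
| Monday's | 4.00 | 23.1 |
| Monday's | 5.00 | 29.0 |
| Monday's | 6.00 | 35.3 |
| Monday's | 8.00 | 44.3 |
| Monday's | 10.0 | 51.2 |
| Tuesday's | 0.500 | 0.3 |
| Tuesday's | 1.33 | 3.7 |
| Tuesday's | 2.50 | 7.9 |
| Tuesday's | 4.00 | 13.6 |
| Tuesday's | 5.00 | 17.4 |
| Tuesday's | 8.00 | 28.1 |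
| Tuesday's | 10.0 | 35.7 |

(standard deviation of a reading: 1 percentage point)

- what was read earlier has a scatter of 1 percentage point, one standard deviation
- at the start none of the gas is in solution

- teal: doubling the transfer coefficient of the gas, all else as stated
- ochre: doubling the saturation concentration of gas, all else as stated

* amount of target at 15 h, in percent of the starting material charged
* the change that raises the amount of target at 15 h, in percent of the starting material charged most ("none" if none brings more than 2 percentage points) (teal / ochre / none)
* amount of target at 15 h, in percent of the starting material charged, after teal

Take the pseudo-first-order case, first order in starting material at held gas, as the zero of the scale: percent curves at different charges coincide, and the ratio of the times to the same percent is 1. Here Monday's run read 13.6% at 2.50 h, and Tuesday's read the same at 4.00 h, a ratio, read with the scatter of these readings, of 1.60 for 4.00 times the charge.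

Where does your flask sit? Its charge is twice Monday's and half Tuesday's, so, assuming the two doublings count equally, take the square root, 1.26: the clock stretch, the factor, read at this held gas, by which one doubling of the charge lengthens the time to a given percent.

What, then, are 15 h in your flask? They are 11.9 h on Monday's clock, past its last reading. Continuing the slope of its last two readings, I reckon 57.6%.

The forecast, higher than my figure, gave 59% (55% to 63%), 61% after teal (57% to 66%) and ochre as best, saying “Doubling saturation probably raises dissolved gas and rate substantially”.

The flask gives 57.8%, and 65.8% after teal; ochre is best, adding 21 percentage points against 8 points.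

    starting material + reagent → target (k = 63.0 M⁻¹ h⁻¹)
    starting material → side product (k = 0.0330 h⁻¹)
    gas ⇌ reagent, rate k3*(csat - [reagent]) (kL = 0.600 h⁻¹)

Both steps ran while starting material fell to 46.5% at 7.50 h, with c_reagent at 64.3% of saturation, and target and side product stood at 35.5% and 18.0%. By 15.0 h, c_reagent was 0.00181 M, with 16.9% starting material left. With its time held, this flask's answer moves by 5 points at a charge of 0.0147 M. Read at 6.0 h, the same flask stands at 4.74 h on Monday's clock, which interpolates to 27.5%; computed, 28.9%.

The readings stem from a simulated flask with constants of no real substance.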